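The cyclobutane is made by one intramolecular enoate–alkene [2+2] photocycloaddition that forms C5–C6 and C10–C11 (locants in the remark below). The feature exploited is that the C1 oxygen and the C9 carbonyl carbon sit 1,4 across the C10–C11 bond of the four-membered ring: C9 is therefore carried as a lactone carbonyl on O–C1. The precursor is an eight-membered (Z)-enoate lactone (O–C9–C10=C5–C4–C3–C2–C1) bearing the C11=C6 alkene on C1; irradiation closes the γ-lactone, the cyclobutane and both seven-membered rings, with C1 fixing the new stereocentres. MeLi then converts the lactone into the C9 methyl ketone, aldol condensation closes the six-membered ring, and a cuprate sets C7.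

Key step: step 9

Remark (own locants, used throughout): C1 = CH–O(angelate); C2, C3 = ring CH2; C4 = C(CH3)(CH2O-tiglate); C5 = cyclobutane CH next to C4; C6 = cyclobutane CH next to C7; C7 = CH(CH3); C8 = CH2; C9 = C=O; C10 = cyclobutane CH next to C9; C11 = cyclobutane C(CH3) next to C1.

Step 1
Reactants: 1 geraniol
Product: 2 (2R,3R)-2,3-epoxygeraniol
Conditions: Ti(OiPr)4 (5 mol %), D-(−)-diethyl tartrate (6 mol %), t-BuOOH, 4 Å MS, CH2Cl2, −20 °C
Reagents that add atoms: tert-butyl hydroperoxide, CC(C)(C)OO
Why: Katsuki–Sharpless asymmetric epoxidation; only the allylic 2,3-alkene reacts, and D-(−)-tartrate should deliver oxygen to the face that gives the (2R,3R)-epoxide, the source of the C4 configuration.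

Step 2
Reactants: 2 (2R,3R)-2,3-epoxygeraniol
Product: 3 tert-butyldimethylsilyl ether of 2
Conditions: TBSCl, imidazole, DMF, 0 °C to rt
Reagents that add atoms: tert-butyldimethylsilyl chloride, CC(C)(C)[Si](C)(C)Cl
Why: Standard silylation of the primary alcohol; the siloxymethyl group is the migrating group of the next step and the lasting protection of the C4 hydroxymethyl group.

Step 3
Reactants: 3 tert-butyldimethylsilyl ether of 2
Product: 4 (2R)-2-[(tert-butyldimethylsilyloxy)methyl]-2,6-dimethylhept-5-enal
Conditions: MeAl(OAr)2 (MABR, Ar = 4-bromo-2,6-di-tert-butylphenyl, from Me3Al and the phenol, 20 mol %), CH2Cl2, −78 to −40 °C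
Reagents that add atoms: none
Why: Maruoka–Yamamoto rearrangement of an epoxy silyl ether (semipinacol type): the bulky aluminium Lewis acid opens the epoxide at the tertiary carbon and the siloxymethyl group shifts anti to the departing oxygen, so the epoxide chirality should be transferred to the quaternary C4 (R in the aldehyde), with C5 as the aldehyde.

Step 4
Reactants: 4 (2R)-2-[(tert-butyldimethylsilyloxy)methyl]-2,6-dimethylhept-5-enal
Product: 5 methyl (2Z,4S)-4-[(tert-butyldimethylsilyloxy)methyl]-4,8-dimethylnona-2,7-dienoate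
Conditions: (CF3CH2O)2P(O)CH2CO2Me, KHMDS, 18-crown-6, THF, −78 °C
Reagents that add atoms: methyl 2-[bis(2,2,2-trifluoroethoxy)phosphoryl]acetate, COC(=O)CP(=O)(OCC(F)(F)F)OCC(F)(F)F
Why: Still–Gennari variant of the Horner–Wadsworth–Emmons olefination; the trifluoroethyl phosphonate should give the Z enoate (C5=C10) needed for the medium-ring lactone, and the aldehyde cannot enolise.

Step 5
Reactants: 5 methyl (2Z,4S)-4-[(tert-butyldimethylsilyloxy)methyl]-4,8-dimethylnona-2,7-dienoate
Product: 6 methyl (2Z,4S)-4-[(tert-butyldimethylsilyloxy)methyl]-4-methyl-7-oxohept-2-enoate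
Conditions: O3, CH2Cl2/MeOH, −78 °C (Sudan Red 7B end point); then Me2S, −78 °C to rt
Reagents that add atoms: ozone, [O-][O+]=O
Why: Ozonolysis with reductive work-up; the electron-rich trisubstituted alkene should be cleaved much faster than the electron-poor enoate, which unveils the C1 aldehyde.

Step 6
Reactants: 6 methyl (2Z,4S)-4-[(tert-butyldimethylsilyloxy)methyl]-4-methyl-7-oxohept-2-enoate; 7 1,1-diethoxybut-2-yne
Product: 10 methyl (2Z,4S,7R,8E)-4-[(tert-butyldimethylsilyloxy)methyl]-10,10-diethoxy-7-hydroxy-4,8-dimethyldeca-2,8-dienoate, via alkenylzirconocene chloride 8 (not isolated), via alkenyl(methyl)zinc 9 (not isolated)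
Conditions: 7, Cp2Zr(H)Cl, CH2Cl2, rt; Me2Zn, toluene, −65 °C; 3-exo-morpholinoisoborneol (MIB, 10 mol %, enantiomer chosen for the 7R carbinol); then 6, −30 to 0 °C
Reagents that add atoms: none
Why: Wipf hydrozirconation–transmetalation–addition: syn addition of Zr–H should place zirconium on the methyl-bearing alkyne carbon (away from the acetal), and after transfer to zinc the ligand-controlled addition to the aldehyde should give the E-trisubstituted allylic alcohol with C1 set R by the amino alcohol (reagent control; the remote C4 has no influence).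

Step 7
Reactants: 10 methyl (2Z,4S,7R,8E)-4-[(tert-butyldimethylsilyloxy)methyl]-10,10-diethoxy-7-hydroxy-4,8-dimethyldeca-2,8-dienoate
Product: 11 (2Z,4S,7R,8E)-4-[(tert-butyldimethylsilyloxy)methyl]-10,10-diethoxy-7-hydroxy-4,8-dimethyldeca-2,8-dienoic acid
Conditions: LiOH·H2O, THF/MeOH/H2O, rt; then cold 0.5 M HCl to pH 4–5
Reagents that add atoms: lithium hydroxide, [Li+].[OH-]
Why: Saponification of the methyl ester; the β-carbon is shielded by the quaternary C4, so oxa-Michael addition of the C1 hydroxyl is not expected, and the acetal should survive the base and the brief mild acidification.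

Step 8
Reactants: 11 (2Z,4S,7R,8E)-4-[(tert-butyldimethylsilyloxy)methyl]-10,10-diethoxy-7-hydroxy-4,8-dimethyldeca-2,8-dienoic acid
Product: 13 (3Z,5S,8R)-5-[(tert-butyldimethylsilyloxy)methyl]-8-[(2E)-4,4-diethoxybut-2-en-2-yl]-5-methyl-5,6,7,8-tetrahydro-2H-oxocin-2-one, via mixed anhydride 12 (not isolated)
Conditions: 2-methyl-6-nitrobenzoic anhydride (MNBA), DMAP, CH2Cl2, slow addition, 2 mM, rt to 40 °C
Reagents that add atoms: none
Why: Shiina macrolactonisation through the mixed anhydride; the Z alkene and the quaternary C4 should preorganise the seco acid for eight-membered ring closure at high dilution, and acylation at oxygen leaves the C1 configuration untouched.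

Step 9
Reactants: 13 (3Z,5S,8R)-5-[(tert-butyldimethylsilyloxy)methyl]-8-[(2E)-4,4-diethoxybut-2-en-2-yl]-5-methyl-5,6,7,8-tetrahydro-2H-oxocin-2-one
Product: 14 tetracyclic γ-lactone photoadduct (cyclobutane C5–C6–C11–C10; lactone O–C9(=O) bridging C1 and C10; C6–CH(OEt)2; C4–CH2OTBS)
Conditions: hν (300 nm), acetone/MeCN, degassed, 5 mM, rt
Reagents that add atoms: none
Why: Acetone-sensitised excitation gives the enoate triplet (1,2-biradical at C10/C5), which should add to the alkene on C1 either by C10–C11 bonding through the three-atom C9–O–C1 tether (1,5-closure, rule of five) or by C5–C6 bonding to the less substituted alkene carbon (α-acyl radical at C10, tertiary radical at C11); both 1,4-biradicals collapse to the same cyclobutane, the closest known type being the straight intramolecular [2+2] photocycloaddition of α,β-unsaturated lactones and allyl acrylates to 3-oxabicyclo[3.2.0]heptan-2-ones. The step closes the five-membered γ-lactone by 5-exo bonding at C11 and the cyclobutane by 1,4-biradical recombination, and with these both seven-membered carbocycles, because C1 and C5 are already joined through C2–C3–C4 in the eight-membered lactone. C11 and C10 are set by the resident C1 stereocentre, since the γ-lactone can only be cis-fused and the C1–C2 chain must reach C5; C5 follows from suprafacial addition to the Z ring alkene (C4 and C9 cis); C6 follows from the E alkene and can be corrected later because it becomes α to the C7 aldehyde. The step needs the straight mode and not the crossed C10–C6/C5–C11 mode: the lactone ring holds the ester in the s-cis geometry that acyclic allyl acrylates lack, the rule of five favours the γ-lactone, and the crossed adduct would have to join the neopentyl C5 to the fully substituted C11. Photodeconjugation of the enoate is excluded because the γ-carbon C4 is quaternary.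

Step 10
Reactants: 14 tetracyclic γ-lactone photoadduct
Product: 15 hydroxy methyl ketone (C10–C(=O)CH3 cis to C1 on the cyclobutane; C1–OH; drawn open, may rest as its five-membered cyclic hemiketal)
Conditions: MeLi (1.1 equiv), THF, −78 °C; aq. NH4Cl
Reagents that add atoms: methyllithium, [Li]C
Why: Addition of an organolithium to a γ-lactone should stop at the lithium hemiketal at −78 °C, so work-up gives the C9 methyl ketone (new methyl = C8) and frees the C1 hydroxyl, with C10 unchanged.

Step 11
Reactants: 15 hydroxy methyl ketone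
Product: 19 tricyclic enone (C7=C8–C9=O; C1–OH; C4–CH2OTBS), via keto aldehyde 16 (not isolated), via C10-epimeric keto aldehyde 17 (not isolated), via aldol adduct 18 (not isolated)
Conditions: 0.5 M HCl, THF, 0 °C to rt; then NaOMe, MeOH, rt
Reagents that add atoms: none
Why: Acetal hydrolysis unmasks the C7 aldehyde, and methoxide should then equilibrate C10 (and C6) through their enolates so that the only isomer able to cyclise, with acetyl and formyl both on the cyclobutane face away from C4 and C1, is drained by intramolecular aldol condensation (C8 onto C7, E1cB dehydration) to the bridged cyclohexenone.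

Step 12
Reactants: 19 tricyclic enone
Product: 20 C7-methyl ketone (C1–OH; C4–CH2OTBS; all ring stereocentres as in the target)
Conditions: Me2CuLi (3 equiv), Et2O, −78 to −20 °C; aq. NH4Cl
Reagents that add atoms: lithium dimethylcuprate, [Li+].C[Cu-]C
Why: Conjugate addition of a Gilman cuprate to the bicyclo[3.1.1]heptenone; the methyl group should enter C7 from the face of the C5–H bridge, anti to the methyl group on C11, as in cuprate additions to apoverbenone, which is the C7 configuration of the target.

Step 13
Reactants: 20 C7-methyl ketone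
Product: 21 C1 angelate (C4–CH2OTBS)
Conditions: angelic acid, 2,4,6-trichlorobenzoyl chloride, Et3N, toluene, rt; then 20, toluene, 75 °C
Reagents that add atoms: angelic acid, C/C=C(/C)C(=O)O
Why: Yamaguchi-type esterification through the angelic 2,4,6-trichlorobenzoic mixed anhydride without nucleophilic catalyst should acylate the hindered C1 hydroxyl with retention at C1 and without Z-to-E isomerisation of the angelate.

Step 14
Reactants: 21 C1 angelate (C4–CH2OTBS)
Product: 22 C1 angelate with free C4–CH2OH
Conditions: HF·pyridine, THF/pyridine, 0 °C to rt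
Reagents that add atoms: none
Why: Fluoride-mediated desilylation under buffered conditions should remove the silyl ether without touching the angelate, the ketone or the epimerisable centres.

Step 15
Reactants: 22 C1 angelate with free C4–CH2OH
Product: 23 CNP0276938.2 (target)
Conditions: tigloyl chloride, pyridine, DMAP (cat.), CH2Cl2, 0 °C to rt
Reagents that add atoms: tigloyl chloride, C/C=C(\C)C(=O)Cl
Why: Acylation of the primary neopentyl alcohol with the configurationally stable E acid chloride (nucleophilic catalysis) should complete the mixed angelate/tiglate diester.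

Compound list
1 | geraniol, (2E)-3,7-dimethylocta-2,6-dien-1-ol | CC(C)=CCC/C(C)=C/CO | starting material
2 | (2R,3R)-2,3-epoxygeraniol | CC(C)=CCC[C@@]1(C)O[C@@H]1CO | intermediate
3 | tert-butyldimethylsilyl ether of 2 | CC(C)=CCC[C@@]1(C)O[C@@H]1CO[Si](C)(C)C(C)(C)C | intermediate
4 | (2R)-2-[(tert-butyldimethylsilyloxy)methyl]-2,6-dimethylhept-5-enal | O=C[C@@](C)(CO[Si](C)(C)C(C)(C)C)CCC=C(C)C | intermediate
5 | methyl (2Z,4S)-4-[(tert-butyldimethylsilyloxy)methyl]-4,8-dimethylnona-2,7-dienoate | COC(=O)/C=C\[C@@](C)(CO[Si](C)(C)C(C)(C)C)CCC=C(C)C | intermediate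
6 | methyl (2Z,4S)-4-[(tert-butyldimethylsilyloxy)methyl]-4-methyl-7-oxohept-2-enoate | COC(=O)/C=C\[C@@](C)(CO[Si](C)(C)C(C)(C)C)CCC=O | intermediate
7 | 1,1-diethoxybut-2-yne | CC#CC(OCC)OCC | starting material
8 | chloro[(2E)-4,4-diethoxybut-2-en-2-yl]zirconocene | CCOC(OCC)/C=C(\C)[Zr](Cl)(C1C=CC=C1)C1C=CC=C1 | intermediate
9 | [(2E)-4,4-diethoxybut-2-en-2-yl](methyl)zinc | CCOC(OCC)/C=C(\C)[Zn]C | intermediate
10 | methyl (2Z,4S,7R,8E)-4-[(tert-butyldimethylsilyloxy)methyl]-10,10-diethoxy-7-hydroxy-4,8-dimethyldeca-2,8-dienoate | COC(=O)/C=C\[C@@](C)(CO[Si](C)(C)C(C)(C)C)CC[C@@H](O)/C(C)=C/C(OCC)OCC | intermediate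
11 | (2Z,4S,7R,8E)-4-[(tert-butyldimethylsilyloxy)methyl]-10,10-diethoxy-7-hydroxy-4,8-dimethyldeca-2,8-dienoic acid | OC(=O)/C=C\[C@@](C)(CO[Si](C)(C)C(C)(C)C)CC[C@@H](O)/C(C)=C/C(OCC)OCC | intermediate
12 | mixed anhydride of 11 with 2-methyl-6-nitrobenzoic acid | Cc1cccc([N+](=O)[O-])c1C(=O)OC(=O)/C=C\[C@@](C)(CO[Si](C)(C)C(C)(C)C)CC[C@@H](O)/C(C)=C/C(OCC)OCC | intermediate
13 | (3Z,5S,8R)-5-[(tert-butyldimethylsilyloxy)methyl]-8-[(2E)-4,4-diethoxybut-2-en-2-yl]-5-methyl-5,6,7,8-tetrahydro-2H-oxocin-2-one | O=C1/C=C\[C@@](C)(CO[Si](C)(C)C(C)(C)C)CC[C@H](/C(C)=C/C(OCC)OCC)O1 | intermediate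
14 | tetracyclic γ-lactone photoadduct (C9 on C10 cis to C1; C7 acetal on C6) | O=C1O[C@@H]2CC[C@](C)(CO[Si](C)(C)C(C)(C)C)[C@H]3[C@H](C(OCC)OCC)[C@]2(C)[C@@H]13 | intermediate
15 | hydroxy methyl ketone (open form of the hemiketal) | O[C@@H]1CC[C@](C)(CO[Si](C)(C)C(C)(C)C)[C@H]2[C@H](C(OCC)OCC)[C@]1(C)[C@H]2C(C)=O | intermediate
16 | keto aldehyde (C6–CHO; acetyl on C10 cis to C1) | O[C@@H]1CC[C@](C)(CO[Si](C)(C)C(C)(C)C)[C@H]2[C@H](C=O)[C@]1(C)[C@H]2C(C)=O | intermediate
17 | C10-epimeric keto aldehyde (acetyl and formyl on the same face) | O[C@@H]1CC[C@](C)(CO[Si](C)(C)C(C)(C)C)[C@H]2[C@H](C=O)[C@]1(C)[C@@H]2C(C)=O | intermediate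
18 | aldol adduct (C7 carbinol, either configuration) | O[C@@H]1CC[C@](C)(CO[Si](C)(C)C(C)(C)C)[C@H]2[C@@H]3C(O)CC(=O)[C@H]2[C@@]31C | intermediate
19 | tricyclic enone (C7=C8–C9=O) | O[C@@H]1CC[C@](C)(CO[Si](C)(C)C(C)(C)C)[C@H]2[C@@H]3C=CC(=O)[C@H]2[C@@]31C | intermediate
20 | C7-methyl ketone with C1–OH and C4–CH2OTBS | O[C@@H]1CC[C@](C)(CO[Si](C)(C)C(C)(C)C)[C@H]2[C@@H]3[C@H](C)CC(=O)[C@H]2[C@@]31C | intermediate
21 | C1 angelate, C4–CH2OTBS | C/C=C(/C)C(=O)O[C@@H]1CC[C@](C)(CO[Si](C)(C)C(C)(C)C)[C@H]2[C@@H]3[C@H](C)CC(=O)[C@H]2[C@@]31C | intermediate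
22 | C1 angelate, C4–CH2OH | C/C=C(/C)C(=O)O[C@@H]1CC[C@](C)(CO)[C@H]2[C@@H]3[C@H](C)CC(=O)[C@H]2[C@@]31C | intermediate
23 | CNP0276938.2 | C/C=C(/C)C(=O)O[C@@H]1CC[C@](C)(COC(=O)/C(C)=C/C)[C@H]2[C@@H]3[C@H](C)CC(=O)[C@H]2[C@@]31C | target

Total step count: 15. Longest linear sequence: 15 steps (1 to 23); compound 7 is used as purchased.

Steps most likely to fail

Step 9. The first bond may form in the crossed sense (C10–C6 through a six-membered lactone with a tertiary radical at C11, then C5–C11), a switch known for 1,6-dienes that carry a substituent on the tethered alkene carbon. Energy transfer to the medium-ring enoate may also be inefficient or be intercepted by oxetane formation with acetone. The fallback is a copper-templated cycloaddition of the ether analogue, a reaction known to give only straight 3-oxabicyclo[3.2.0]heptanes from diallyl ethers. It sets out from 10: DIBAL-H should reduce the ester to the (Z)-allylic diol F1; selective tosylation of the primary allylic hydroxyl followed by NaH at high dilution should close the eight-membered cyclic ether F2 (Williamson etherification); CuOTf-catalysed irradiation (254 nm, Et2O, Salomon–Kochi conditions) should give the tetracyclic ether F3; RuCl3/NaIO4 should oxidise the ring CH2 next to oxygen to the lactone carbonyl, rejoining the route at 14.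

Step 8. Oligomerisation may outrun eight-membered ring closure, and the activated Z acid may isomerise to E. The fallback closes the ring by olefin metathesis at C5=C10 instead of at the ester. It sets out from 4: Wittig methylenation (Ph3P=CH2) should give the diene F4; selective ozonolysis of the trisubstituted alkene should give the aldehyde F5; the alkenylzinc addition of step 6 should give the allylic alcohol F6; acryloyl chloride/Et3N should give the acrylate F7; ring-closing metathesis (second-generation Grubbs catalyst RuCl2(=CHPh)(PCy3)(H2IMes), toluene, 80 °C, high dilution) should form the Z enoate and rejoin the route at 13.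

Step 6. Facial selectivity in the addition to an unbranched aldehyde may be incomplete, and part of the hydrozirconation may occur at the wrong alkyne carbon. The fallback sets C1 by reduction instead of by C–C bond formation. It sets out from 6: the same alkenylzinc addition without ligand should give the carbinol F8 as a mixture of C1 epimers; Dess–Martin periodinane should give the α-methyl enone F9; Corey–Bakshi–Shibata reduction ((S)-Me-CBS oxazaborolidine, catecholborane, −78 °C, alkenyl as the large group) should give the R carbinol and rejoin the route at 10.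

Further compounds
F1 | step 9 | (2Z,4S,7R,8E)-4-[(tert-butyldimethylsilyloxy)methyl]-10,10-diethoxy-4,8-dimethyldeca-2,8-diene-1,7-diol | OC/C=C\[C@@](C)(CO[Si](C)(C)C(C)(C)C)CC[C@@H](O)/C(C)=C/C(OCC)OCC
F2 | step 9 | (3Z,5S,8R)-5-[(tert-butyldimethylsilyloxy)methyl]-8-[(2E)-4,4-diethoxybut-2-en-2-yl]-5-methyl-5,6,7,8-tetrahydro-2H-oxocine | C1/C=C\[C@@](C)(CO[Si](C)(C)C(C)(C)C)CC[C@H](/C(C)=C/C(OCC)OCC)O1
F3 | step 9 | tetracyclic ether photoadduct (14 with CH2 in place of the lactone C=O) | C1O[C@@H]2CC[C@](C)(CO[Si](C)(C)C(C)(C)C)[C@H]3[C@H](C(OCC)OCC)[C@]2(C)[C@@H]13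
F4 | step 8 | tert-butyl{[(2S)-2-ethenyl-2,6-dimethylhept-5-enyl]oxy}dimethylsilane | C=C[C@@](C)(CO[Si](C)(C)C(C)(C)C)CCC=C(C)C
F5 | step 8 | (4S)-4-[(tert-butyldimethylsilyloxy)methyl]-4-methylhex-5-enal | C=C[C@@](C)(CO[Si](C)(C)C(C)(C)C)CCC=O
F6 | step 8 | (2E,4R,7S)-7-[(tert-butyldimethylsilyloxy)methyl]-1,1-diethoxy-3,7-dimethylnona-2,8-dien-4-ol | C=C[C@@](C)(CO[Si](C)(C)C(C)(C)C)CC[C@@H](O)/C(C)=C/C(OCC)OCC
F7 | step 8 | acrylate ester of F6 | C=C[C@@](C)(CO[Si](C)(C)C(C)(C)C)CC[C@@H](OC(=O)C=C)/C(C)=C/C(OCC)OCC
F8 | step 6 | methyl (2Z,4S,8E)-4-[(tert-butyldimethylsilyloxy)methyl]-10,10-diethoxy-7-hydroxy-4,8-dimethyldeca-2,8-dienoate (C7 epimer mixture) | COC(=O)/C=C\[C@@](C)(CO[Si](C)(C)C(C)(C)C)CCC(O)/C(C)=C/C(OCC)OCC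
F9 | step 6 | methyl (2Z,4S,8E)-4-[(tert-butyldimethylsilyloxy)methyl]-10,10-diethoxy-4,8-dimethyl-7-oxodeca-2,8-dienoate | COC(=O)/C=C\[C@@](C)(CO[Si](C)(C)C(C)(C)C)CCC(=O)/C(C)=C/C(OCC)OCC
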